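**Retrosynthetic overview**

1. Germacrane numbering is used: ten-membered ring C1–C10 with the C1=C10 and C4=C5 alkenes (C14 = CH2OAc carbon on C10, C15 = formyl carbon on C4); γ-lactone ring C6–O–C12(=O)–C11(=C13)–C7; C8 carries the 2-(hydroxymethyl)acrylate. Last disconnections: the C8 ester and the C15 aldehyde (from a PMB-protected allylic alcohol).
2. Key disconnection: ring bond C7–C8, made by an intramolecular Nozaki–Hiyama–Kishi allylation. The enabling feature is the α-methylene-γ-lactone fused at C6–C7 next to oxygenated C8: O–C8–C7–C11(=C13) is a homoallylic alcohol, so the isomeric butenolide (C7=C11 inside the lactone ring, bromine on C13) is an allyl-metal precursor whose γ-carbon is C7. Closing it onto a C8 aldehyde builds the ten-membered ring, the exocyclic methylene and the C7 and C8 stereocentres in one operation, from C6 alone.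
3. The butenolide comes from a propargylic alcohol (C6 set by catalytic asymmetric alkynylation of an enal) by directed trans-hydroalumination/iodination and carbonylative lactonisation.
4. The open chain comes from a B-alkyl Suzuki coupling (bond C3–C4) of a dienyl acetate (acrolein plus a butyrolactone ylide; fixes C1=C10) with a Z-iodo-allylic alcohol (from but-2-yne-1,4-diol; fixes C4=C5).
5. Ring order: γ-lactone first (as the butenolide), ten-membered carbocycle second.

Key step: step 18

Remark: both ring alkenes of the target are E by the sequence rules but carry the ring carbons cis; every alkene-forming step is planned for that geometry.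
Assumption: (S,S)-ProPhenol is written for step 10; the sense of induction on this β,β-disubstituted enal is assumed, not known, so the R configuration of the product is to be confirmed (Mosher esters) and the (R,R)-ligand used if the opposite alcohol forms.

**Route**

Step 1
Reactants: 1 acrolein; 2 α-(triphenylphosphoranylidene)-γ-butyrolactone
Product: 3 (E)-3-(prop-2-en-1-ylidene)oxolan-2-one
Conditions: CH2Cl2, 0 °C to rt
Reagents that add atoms: none
Why: Wittig olefination with a lactone-stabilised ylide is E-selective, so the lactone carbonyl (later C14) ends up trans to the vinyl group, which is the C1=C10 geometry of the target.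

Step 2
Reactants: 3
Product: 6 (E)-2-[2-(tert-butyldimethylsilyloxy)ethyl]penta-2,4-dienoic acid, via sodium hydroxy-dienoate 4 (not isolated), via bis-silylated dienoate 5 (not isolated)
Conditions: NaOH (1.05 equiv), THF/H2O, 0 °C to rt, evaporation to dryness; TBSCl (2.3 equiv), imidazole, DMF, rt; then AcOH/THF/H2O, rt
Reagents that add atoms: sodium hydroxide ([Na+].[OH-]); tert-butyldimethylsilyl chloride (CC(C)(C)[Si](C)(C)Cl)
Why: Lactone saponification, silylation of both oxygens and selective hydrolysis of the labile silyl ester should leave C8 as a TBS ether and C14 as the free acid, which differentiates the two oxygenated carbons.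

Step 3
Reactants: 6
Product: 8 (E)-2-[2-(tert-butyldimethylsilyloxy)ethyl]penta-2,4-dien-1-ol, via isobutyl carbonic mixed anhydride 7 (not isolated)
Conditions: i-BuOCOCl, N-methylmorpholine, THF, −15 °C; then NaBH4, H2O, 0 °C
Reagents that add atoms: none
Why: Mixed-anhydride activation and NaBH4 reduction should take the conjugated acid to the allylic alcohol without touching the diene or the silyl ether.

Step 4
Reactants: 8
Product: 9 (E)-2-[2-(tert-butyldimethylsilyloxy)ethyl]penta-2,4-dien-1-yl acetate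
Conditions: Ac2O, pyridine, DMAP (cat.), CH2Cl2, 0 °C
Reagents that add atoms: acetic anhydride (CC(=O)OC(C)=O)
Why: Acetylation masks the C14 hydroxyl through the coupling, allylic oxidation and alkynylation; this acetate is a temporary mask that step 11 removes.

Step 5
Reactants: 10 but-2-yne-1,4-diol
Product: 12 4-[(4-methoxybenzyl)oxy]but-2-yn-1-ol, via monosodium alkoxide 11 (not isolated)
Conditions: 10 (3 equiv), NaH (1 equiv), THF/DMF, 0 °C; then PMBCl (1 equiv), Bu4NI (cat.), rt
Reagents that add atoms: 4-methoxybenzyl chloride (COc1ccc(CCl)cc1)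
Why: Williamson etherification of the diol used in excess should give the mono-PMB ether, which marks the later C15 oxygen.

Step 6
Reactants: 12
Product: 14 (Z)-3-iodo-4-[(4-methoxybenzyl)oxy]but-2-en-1-ol, via cyclic vinylalanate 13 (not isolated)
Conditions: NaAlH2(OCH2CH2OMe)2 (Red-Al, 1.6 equiv), THF, 0 °C; then I2, −78 to 0 °C; aq. potassium sodium tartrate
Reagents that add atoms: iodine (II)
Why: Hydroxyl-directed trans-hydroalumination puts hydride on the alkyne carbon next to the carbinol (C5) and aluminium on the remote one (C4), and iodinolysis with retention should give the Z-iodide with iodine cis to the CH2OH group.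

Step 7
Reactants: 9; 14
Product: 16 (2E,6E)-7-(acetoxymethyl)-9-(tert-butyldimethylsilyloxy)-3-[(4-methoxybenzyloxy)methyl]nona-2,6-dien-1-ol, via B-alkyl-9-BBN adduct 15 (not isolated)
Conditions: 9 (1.2 equiv), 9-BBN, THF, 0 °C to rt; then 14, Pd(dppf)Cl2 (5 mol %), AsPh3, K3PO4 (aq), DMF, rt
Reagents that add atoms: none
Why: 9-BBN should add only to the terminal vinyl group of the diene (boron on C3), and the B-alkyl Suzuki–Miyaura coupling forms C3–C4 with retention of the vinyl iodide geometry, so both trisubstituted alkenes are in place.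

Step 8
Reactants: 16
Product: 17 (2E,6E)-7-(acetoxymethyl)-9-(tert-butyldimethylsilyloxy)-3-[(4-methoxybenzyloxy)methyl]nona-2,6-dienal
Conditions: MnO2 (activated, excess), CH2Cl2, rt
Reagents that add atoms: none
Why: Allylic oxidation with MnO2 should give the enal without isomerising the trisubstituted alkene, the C6 hydroxyl being the only free one.

Step 9
Reactants: 18 prop-2-yn-1-ol
Product: 19 triethyl(prop-2-yn-1-yloxy)silane
Conditions: TESCl, imidazole, CH2Cl2, 0 °C
Reagents that add atoms: chlorotriethylsilane (CC[Si](CC)(CC)Cl)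
Why: Silyl ether formation gives the alkyne that delivers C7, C11 and C13 with a C13 oxygen that can be freed selectively later.

Step 10
Reactants: 17; 19
Product: 21 (4R,5E,9E)-10-(acetoxymethyl)-12-(tert-butyldimethylsilyloxy)-6-[(4-methoxybenzyloxy)methyl]-1-(triethylsilyloxy)dodeca-5,9-dien-2-yn-4-ol, via methyl(alkynyl)zinc reagent 20 (not isolated)
Conditions: 19 (2.5 equiv), Me2Zn (3 equiv), (S,S)-ProPhenol (20 mol %), Ph3PO (40 mol %), toluene, 0–4 °C
Reagents that add atoms: none
Why: Zinc–ProPhenol-catalysed asymmetric alkynylation of an enal, in which the chiral dinuclear zinc catalyst should deliver the alkynyl group to the Si face of the aldehyde and set C6 as R, the only stereocentre made by catalysis.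

Step 11
Reactants: 21
Product: 23 (2Z,4R,5E,9E)-10-(hydroxymethyl)-2-iodo-6-[(4-methoxybenzyloxy)methyl]-12-(tert-butyldimethylsilyloxy)-1-(triethylsilyloxy)dodeca-2,5,9-trien-4-ol, via cyclic vinylalanate 22 (not isolated)
Conditions: NaAlH2(OCH2CH2OMe)2 (5 equiv), THF, −20 to 0 °C; then I2, −78 to −20 °C; aq. potassium sodium tartrate
Reagents that add atoms: iodine (II)
Why: The C6 alkoxide directs trans-hydroalumination of the alkyne (hydride to C7, aluminium to C11) and iodinolysis should give the iodide cis to C6, while the excess hydride reduces off the temporary C14 acetate.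

Step 12
Reactants: 23
Product: 24 (R)-5-[(1E,5E)-8-(tert-butyldimethylsilyloxy)-6-(hydroxymethyl)-2-[(4-methoxybenzyloxy)methyl]octa-1,5-dien-1-yl]-3-[(triethylsilyloxy)methyl]furan-2(5H)-one
Conditions: Pd(PPh3)2Cl2 (5 mol %), CO (1 atm), K2CO3, THF, rt to 35 °C
Reagents that add atoms: carbon monoxide ([C-]#[O+])
Why: Carbonylative lactonisation, in which oxidative addition of zerovalent palladium to the C11–I bond, CO insertion and capture of the acylpalladium by the cis C6 hydroxyl should close the butenolide, the remote C14 hydroxyl being unable to compete.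

Step 13
Reactants: 24
Product: 25 (R)-5-[(1E,5E)-6-(acetoxymethyl)-8-(tert-butyldimethylsilyloxy)-2-[(4-methoxybenzyloxy)methyl]octa-1,5-dien-1-yl]-3-[(triethylsilyloxy)methyl]furan-2(5H)-one
Conditions: Ac2O, pyridine, CH2Cl2, 0 °C
Reagents that add atoms: acetic anhydride (CC(=O)OC(C)=O)
Why: Acetylation of the only free hydroxyl (C14) installs the acetate of the target.

Step 14
Reactants: 25
Product: 26 (R)-5-[(1E,5E)-6-(acetoxymethyl)-8-(tert-butyldimethylsilyloxy)-2-[(4-methoxybenzyloxy)methyl]octa-1,5-dien-1-yl]-3-(hydroxymethyl)furan-2(5H)-one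
Conditions: PPTS (cat.), MeOH/CH2Cl2, 0 °C
Reagents that add atoms: none
Why: Acid-catalysed methanolysis should remove the primary TES ether much faster than the primary TBS ether, freeing only the C13 hydroxyl.

Step 15
Reactants: 26
Product: 27 (R)-5-[(1E,5E)-6-(acetoxymethyl)-8-(tert-butyldimethylsilyloxy)-2-[(4-methoxybenzyloxy)methyl]octa-1,5-dien-1-yl]-3-(bromomethyl)furan-2(5H)-one
Conditions: CBr4, PPh3, CH2Cl2, 0 °C
Reagents that add atoms: tetrabromomethane (BrC(Br)(Br)Br)
Why: Appel bromination should convert the allylic C13 alcohol into the bromide under neutral conditions that leave C6 untouched.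

Step 16
Reactants: 27
Product: 28 (R)-5-[(1E,5E)-6-(acetoxymethyl)-8-hydroxy-2-[(4-methoxybenzyloxy)methyl]octa-1,5-dien-1-yl]-3-(bromomethyl)furan-2(5H)-one
Conditions: HF (48 % aq), MeCN, 0 °C
Reagents that add atoms: none
Why: Aqueous HF should cleave the primary TBS ether (desilylation) while the PMB ether, acetate, lactone and allylic bromide survive.

Step 17
Reactants: 28
Product: 29 (R)-5-[(1E,5E)-6-(acetoxymethyl)-2-[(4-methoxybenzyloxy)methyl]-8-oxoocta-1,5-dien-1-yl]-3-(bromomethyl)furan-2(5H)-one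
Conditions: Dess–Martin periodinane, NaHCO3, CH2Cl2, 0 °C; used at once without chromatography
Reagents that add atoms: none
Why: Buffered Dess–Martin oxidation should give the β,γ-unsaturated C8 aldehyde without moving the C1=C10 double bond into conjugation.

Step 18
Reactants: 29
Product: 31 (3aR,4S,6E,10E,11aR)-6-(acetoxymethyl)-4-hydroxy-10-[(4-methoxybenzyloxy)methyl]-3-methylene-3a,4,5,8,9,11a-hexahydrocyclodeca[b]furan-2(3H)-one, via allylchromium species 30 (not isolated)
Conditions: CrCl2 (8 equiv), degassed THF, rt; 29 added by syringe pump over 8 h to a final 2 mM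
Reagents that add atoms: none
Why: Two equivalents of CrCl2 reduce the allylic C13–Br bond to the allylchromium 30 (trivalent chromium), whose γ-carbon C7 adds to the C8 aldehyde through a closed six-membered chair transition state, so that the double bond moves from C7=C11 (in the lactone ring) to C11=C13 (exocyclic) as C7–C8 forms; this is a Nozaki–Hiyama–Kishi allylation, the closest known cases being the chromium-mediated allylation of aldehydes with 3-(bromomethyl)furan-2(5H)-ones and the intramolecular allylation of 2-(bromomethyl)acrylates that closes germacrane rings. The ten-membered carbocycle is closed in the 10-exo-trig mode, the carbonyl oxygen staying outside the ring. C7 is controlled by C6: the chain should reach C7 on the butenolide face anti to the C5 substituent, which gives the trans-fused lactone (6R,7R). C8 is controlled by the chair: the butenolide ring holds C6 trans to C13 across C7=C11 (an E-type γ-substituted allyl metal) and C9 sits pseudo-equatorial, which gives the anti C7/C8 pair, that is 8S. The step needs γ- over α-attack (secured by the closed transition state), ring closure over oligomerisation (high dilution and slow addition, helped by the two ring-cis trisubstituted alkenes that already fold the chain) and a single electrophile (C15 is kept as an ether so no second aldehyde is present, and acetate, PMB ether and lactone are inert to CrCl2).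

Step 19
Reactants: 32 ethyl 2-(hydroxymethyl)acrylate
Product: 33 ethyl 2-[(tert-butyldimethylsilyloxy)methyl]acrylate
Conditions: TBSCl, imidazole, CH2Cl2, 0 °C to rt
Reagents that add atoms: tert-butyldimethylsilyl chloride (CC(C)(C)[Si](C)(C)Cl)
Why: Silyl ether formation protects the hydroxyl of the side-chain acid.

Step 20
Reactants: 33
Product: 35 2-[(tert-butyldimethylsilyloxy)methyl]acrylic acid, via lithium carboxylate 34 (not isolated)
Conditions: LiOH, THF/H2O, 0 °C to rt; then 1 M HCl to pH 3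
Reagents that add atoms: lithium hydroxide ([Li+].[OH-])
Why: Ester saponification at low temperature should give the acid without conjugate addition to the acrylate.

Step 21
Reactants: 31; 35
Product: 37 (3aR,4S,6E,10E,11aR)-6-(acetoxymethyl)-10-[(4-methoxybenzyloxy)methyl]-3-methylene-2-oxo-2,3,3a,4,5,8,9,11a-octahydrocyclodeca[b]furan-4-yl 2-[(tert-butyldimethylsilyloxy)methyl]acrylate, via Yamaguchi mixed anhydride 36 (not isolated)
Conditions: 35, 2,4,6-trichlorobenzoyl chloride, Et3N, THF, rt; then 31, DMAP, toluene, rt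
Reagents that add atoms: none
Why: Yamaguchi esterification should acylate the hindered C8 alcohol on oxygen with retention at C8, fast enough to forestall translactonisation to C8.

Step 22
Reactants: 37
Product: 38 (3aR,4S,6E,10E,11aR)-6-(acetoxymethyl)-10-(hydroxymethyl)-3-methylene-2-oxo-2,3,3a,4,5,8,9,11a-octahydrocyclodeca[b]furan-4-yl 2-[(tert-butyldimethylsilyloxy)methyl]acrylate
Conditions: DDQ, CH2Cl2/pH 7 buffer, 0 °C to rt
Reagents that add atoms: none
Why: Oxidative cleavage of the PMB ether should free only the C15 hydroxyl.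

Step 23
Reactants: 38
Product: 39 (3aR,4S,6E,10E,11aR)-6-(acetoxymethyl)-10-formyl-3-methylene-2-oxo-2,3,3a,4,5,8,9,11a-octahydrocyclodeca[b]furan-4-yl 2-[(tert-butyldimethylsilyloxy)methyl]acrylate
Conditions: MnO2 (activated, excess), CH2Cl2, rt
Reagents that add atoms: none
Why: Allylic oxidation with MnO2 should give the C15 enal, the other primary oxygen still being silylated.

Step 24
Reactants: 39
Product: 40 (3aR,4S,6E,10E,11aR)-6-(acetoxymethyl)-10-formyl-3-methylene-2-oxo-2,3,3a,4,5,8,9,11a-octahydrocyclodeca[b]furan-4-yl 2-(hydroxymethyl)acrylate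
Conditions: HF·pyridine, pyridine/THF, 0 °C to rt
Reagents that add atoms: none
Why: Buffered HF desilylation should free the side-chain hydroxyl and leave the enal, acetate and α-methylene lactone untouched.

**Compound list**

1 | acrolein (prop-2-enal) | C=CC=O | starting material
2 | α-(triphenylphosphoranylidene)-γ-butyrolactone | O=C1OCCC1=P(c1ccccc1)(c1ccccc1)c1ccccc1 | starting material
3 | (E)-3-(prop-2-en-1-ylidene)oxolan-2-one | O=C1OCC/C1=C\C=C | intermediate
4 | sodium (E)-2-(2-hydroxyethyl)penta-2,4-dienoate | [Na+].[O-]C(=O)/C(CCO)=C/C=C | intermediate (not isolated)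
5 | tert-butyldimethylsilyl (E)-2-[2-(tert-butyldimethylsilyloxy)ethyl]penta-2,4-dienoate | CC(C)(C)[Si](C)(C)OC(=O)/C(CCO[Si](C)(C)C(C)(C)C)=C/C=C | intermediate (not isolated)
6 | (E)-2-[2-(tert-butyldimethylsilyloxy)ethyl]penta-2,4-dienoic acid | OC(=O)/C(CCO[Si](C)(C)C(C)(C)C)=C/C=C | intermediate
7 | mixed anhydride of 6 and isobutyl hydrogen carbonate | CC(C)COC(=O)OC(=O)/C(CCO[Si](C)(C)C(C)(C)C)=C/C=C | intermediate (not isolated)
8 | (E)-2-[2-(tert-butyldimethylsilyloxy)ethyl]penta-2,4-dien-1-ol | OC/C(CCO[Si](C)(C)C(C)(C)C)=C/C=C | intermediate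
9 | (E)-2-[2-(tert-butyldimethylsilyloxy)ethyl]penta-2,4-dien-1-yl acetate | CC(=O)OC/C(CCO[Si](C)(C)C(C)(C)C)=C/C=C | intermediate
10 | but-2-yne-1,4-diol | OCC#CCO | starting material
11 | monosodium alkoxide of but-2-yne-1,4-diol | [Na+].[O-]CC#CCO | intermediate (not isolated)
12 | 4-[(4-methoxybenzyl)oxy]but-2-yn-1-ol | COc1ccc(COCC#CCO)cc1 | intermediate
13 | sodium 2,2-bis(2-methoxyethoxy)-3-[(4-methoxybenzyloxy)methyl]-2,5-dihydro-1,2-oxaluminol-2-uide (cyclic vinylalanate) | [Na+].COCCO[Al-]1(OCCOC)OCC=C1COCc1ccc(OC)cc1 | intermediate (not isolated)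
14 | (Z)-3-iodo-4-[(4-methoxybenzyl)oxy]but-2-en-1-ol | OC/C=C(\I)COCc1ccc(OC)cc1 | intermediate
15 | (E)-5-(9-borabicyclo[3.3.1]nonan-9-yl)-2-[2-(tert-butyldimethylsilyloxy)ethyl]pent-2-en-1-yl acetate | CC(=O)OC/C(CCO[Si](C)(C)C(C)(C)C)=C/CCB1C2CCCC1CCC2 | intermediate (not isolated)
16 | (2E,6E)-7-(acetoxymethyl)-9-(tert-butyldimethylsilyloxy)-3-[(4-methoxybenzyloxy)methyl]nona-2,6-dien-1-ol | CC(=O)OC/C(CCO[Si](C)(C)C(C)(C)C)=C/CC/C(COCc1ccc(OC)cc1)=C\CO | intermediate
17 | (2E,6E)-7-(acetoxymethyl)-9-(tert-butyldimethylsilyloxy)-3-[(4-methoxybenzyloxy)methyl]nona-2,6-dienal | CC(=O)OC/C(CCO[Si](C)(C)C(C)(C)C)=C/CC/C(COCc1ccc(OC)cc1)=C\C=O | intermediate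
18 | prop-2-yn-1-ol | C#CCO | starting material
19 | triethyl(prop-2-yn-1-yloxy)silane | C#CCO[Si](CC)(CC)CC | intermediate
20 | methyl[3-(triethylsilyloxy)prop-1-yn-1-yl]zinc | C[Zn]C#CCO[Si](CC)(CC)CC | intermediate (not isolated)
21 | (4R,5E,9E)-10-(acetoxymethyl)-12-(tert-butyldimethylsilyloxy)-6-[(4-methoxybenzyloxy)methyl]-1-(triethylsilyloxy)dodeca-5,9-dien-2-yn-4-ol | CC(=O)OC/C(CCO[Si](C)(C)C(C)(C)C)=C/CC/C(COCc1ccc(OC)cc1)=C\[C@@H](O)C#CCO[Si](CC)(CC)CC | intermediate
22 | disodium salt of the cyclic vinylalanate from 21 (aluminium bound to the C6 oxygen and to C11; C14 alkoxide) | [Na+].[Na+].[O-]C/C(CCO[Si](C)(C)C(C)(C)C)=C/CC/C(COCc1ccc(OC)cc1)=C\[C@H]1O[Al-](OCCOC)(OCCOC)C(CO[Si](CC)(CC)CC)=C1 | intermediate (not isolated)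
23 | (2Z,4R,5E,9E)-10-(hydroxymethyl)-2-iodo-6-[(4-methoxybenzyloxy)methyl]-12-(tert-butyldimethylsilyloxy)-1-(triethylsilyloxy)dodeca-2,5,9-trien-4-ol | OC/C(CCO[Si](C)(C)C(C)(C)C)=C/CC/C(COCc1ccc(OC)cc1)=C\[C@@H](O)/C=C(\I)CO[Si](CC)(CC)CC | intermediate
24 | (R)-5-[(1E,5E)-8-(tert-butyldimethylsilyloxy)-6-(hydroxymethyl)-2-[(4-methoxybenzyloxy)methyl]octa-1,5-dien-1-yl]-3-[(triethylsilyloxy)methyl]furan-2(5H)-one | OC/C(CCO[Si](C)(C)C(C)(C)C)=C/CC/C(COCc1ccc(OC)cc1)=C\[C@H]1OC(=O)C(CO[Si](CC)(CC)CC)=C1 | intermediate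
25 | (R)-5-[(1E,5E)-6-(acetoxymethyl)-8-(tert-butyldimethylsilyloxy)-2-[(4-methoxybenzyloxy)methyl]octa-1,5-dien-1-yl]-3-[(triethylsilyloxy)methyl]furan-2(5H)-one | CC(=O)OC/C(CCO[Si](C)(C)C(C)(C)C)=C/CC/C(COCc1ccc(OC)cc1)=C\[C@H]1OC(=O)C(CO[Si](CC)(CC)CC)=C1 | intermediate
26 | (R)-5-[(1E,5E)-6-(acetoxymethyl)-8-(tert-butyldimethylsilyloxy)-2-[(4-methoxybenzyloxy)methyl]octa-1,5-dien-1-yl]-3-(hydroxymethyl)furan-2(5H)-one | CC(=O)OC/C(CCO[Si](C)(C)C(C)(C)C)=C/CC/C(COCc1ccc(OC)cc1)=C\[C@H]1OC(=O)C(CO)=C1 | intermediate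
27 | (R)-5-[(1E,5E)-6-(acetoxymethyl)-8-(tert-butyldimethylsilyloxy)-2-[(4-methoxybenzyloxy)methyl]octa-1,5-dien-1-yl]-3-(bromomethyl)furan-2(5H)-one | CC(=O)OC/C(CCO[Si](C)(C)C(C)(C)C)=C/CC/C(COCc1ccc(OC)cc1)=C\[C@H]1OC(=O)C(CBr)=C1 | intermediate
28 | (R)-5-[(1E,5E)-6-(acetoxymethyl)-8-hydroxy-2-[(4-methoxybenzyloxy)methyl]octa-1,5-dien-1-yl]-3-(bromomethyl)furan-2(5H)-one | CC(=O)OC/C(CCO)=C/CC/C(COCc1ccc(OC)cc1)=C\[C@H]1OC(=O)C(CBr)=C1 | intermediate
29 | (R)-5-[(1E,5E)-6-(acetoxymethyl)-2-[(4-methoxybenzyloxy)methyl]-8-oxoocta-1,5-dien-1-yl]-3-(bromomethyl)furan-2(5H)-one | CC(=O)OC/C(CC=O)=C/CC/C(COCc1ccc(OC)cc1)=C\[C@H]1OC(=O)C(CBr)=C1 | intermediate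
30 | dichloro{[(R)-5-substituted 2-oxo-2,5-dihydrofuran-3-yl]methyl}chromium from 29 (CrCl2 group in place of bromine) | CC(=O)OC/C(CC=O)=C/CC/C(COCc1ccc(OC)cc1)=C\[C@H]1OC(=O)C(C[Cr](Cl)Cl)=C1 | intermediate (not isolated)
31 | (3aR,4S,6E,10E,11aR)-6-(acetoxymethyl)-4-hydroxy-10-[(4-methoxybenzyloxy)methyl]-3-methylene-3a,4,5,8,9,11a-hexahydrocyclodeca[b]furan-2(3H)-one | O[C@H]1C/C(COC(C)=O)=C\CC/C(COCc3ccc(OC)cc3)=C\[C@H]2OC(=O)C(=C)[C@H]12 | intermediate
32 | ethyl 2-(hydroxymethyl)acrylate | C=C(CO)C(=O)OCC | starting material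
33 | ethyl 2-[(tert-butyldimethylsilyloxy)methyl]acrylate | C=C(CO[Si](C)(C)C(C)(C)C)C(=O)OCC | intermediate
34 | lithium 2-[(tert-butyldimethylsilyloxy)methyl]acrylate | [Li+].[O-]C(=O)C(=C)CO[Si](C)(C)C(C)(C)C | intermediate (not isolated)
35 | 2-[(tert-butyldimethylsilyloxy)methyl]acrylic acid | C=C(CO[Si](C)(C)C(C)(C)C)C(O)=O | intermediate
36 | 2-[(tert-butyldimethylsilyloxy)methyl]acrylic 2,4,6-trichlorobenzoic anhydride | C=C(CO[Si](C)(C)C(C)(C)C)C(=O)OC(=O)c1c(Cl)cc(Cl)cc1Cl | intermediate (not isolated)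
37 | (3aR,4S,6E,10E,11aR)-6-(acetoxymethyl)-10-[(4-methoxybenzyloxy)methyl]-3-methylene-2-oxo-2,3,3a,4,5,8,9,11a-octahydrocyclodeca[b]furan-4-yl 2-[(tert-butyldimethylsilyloxy)methyl]acrylate | C=C(CO[Si](C)(C)C(C)(C)C)C(=O)O[C@H]1C/C(COC(C)=O)=C\CC/C(COCc3ccc(OC)cc3)=C\[C@H]2OC(=O)C(=C)[C@H]12 | intermediate
38 | (3aR,4S,6E,10E,11aR)-6-(acetoxymethyl)-10-(hydroxymethyl)-3-methylene-2-oxo-2,3,3a,4,5,8,9,11a-octahydrocyclodeca[b]furan-4-yl 2-[(tert-butyldimethylsilyloxy)methyl]acrylate | C=C(CO[Si](C)(C)C(C)(C)C)C(=O)O[C@H]1C/C(COC(C)=O)=C\CC/C(CO)=C\[C@H]2OC(=O)C(=C)[C@H]12 | intermediate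
39 | (3aR,4S,6E,10E,11aR)-6-(acetoxymethyl)-10-formyl-3-methylene-2-oxo-2,3,3a,4,5,8,9,11a-octahydrocyclodeca[b]furan-4-yl 2-[(tert-butyldimethylsilyloxy)methyl]acrylate | C=C(CO[Si](C)(C)C(C)(C)C)C(=O)O[C@H]1C/C(COC(C)=O)=C\CC/C(C=O)=C\[C@H]2OC(=O)C(=C)[C@H]12 | intermediate
40 | (3aR,4S,6E,10E,11aR)-6-(acetoxymethyl)-10-formyl-3-methylene-2-oxo-2,3,3a,4,5,8,9,11a-octahydrocyclodeca[b]furan-4-yl 2-(hydroxymethyl)acrylate (CNP0198933.2) | C=C(CO)C(=O)O[C@H]1C/C(COC(C)=O)=C\CC/C(C=O)=C\[C@H]2OC(=O)C(=C)[C@H]12 | target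

**Step count and risks**

Total step count: 24. Longest linear sequence: 19 steps (steps 1–4, 7, 8, 10–18, 21–24, from acrolein); steps 5–6, 9 and 19–20 are side branches.

The three steps most likely to fail:

Step 18 (ring closure). Intermolecular allylation may outrun the ten-membered ring closure and give oligomers, the allylchromium may be protonated before it reaches the aldehyde, or the aldehyde may be delivered to the butenolide face syn to C5 (cis-fused lactone). The fallback replaces the transient allylchromium by an isolable allylboron reagent that cyclises without a reductant. It sets out from bromide 27: borylation with bis(pinacolato)diboron under Pd2(dba)3 catalysis should give the pinacol allylboronate F1, aqueous HF in MeCN the primary alcohol F2, and buffered Dess–Martin oxidation the boronate aldehyde F3. F3 can be held at high dilution in toluene at 60–80 °C (or with catalytic Sc(OTf)3 at 0 °C) until the intramolecular allylboration, which passes through the same chair arrangement, is complete. The resulting cyclic pinacol borate F4 is hydrolysed on aqueous work-up, and the route is rejoined at 31.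

Step 10 (asymmetric alkynylation). Low enantioselectivity, or the wrong sense of induction, on the β,β-disubstituted enal. The fallback forms the C6–C7 bond without stereocontrol and sets C6 by reagent-controlled reduction. It sets out from enal 17: addition of the lithium acetylide of 19 (n-BuLi, THF, −78 °C) should give the racemic propargylic alcohol F5, and MnO2 should oxidise it to the alkynyl ketone F6. Midland reduction with (R)-Alpine-Borane, in which the alkyne acts as the small group, is expected to return the (R)-alcohol 21 by analogy with simple alkynyl ketones.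

Step 12 (carbonylative lactonisation). Erosion of the C6 configuration, either by base-mediated γ-deprotonation of the newly formed alkenyl butenolide or by ionisation of its allylic C6–O bond by zerovalent palladium. The fallback is carboxylation of a vinyllithium at low temperature, without palladium and without base at the butenolide stage. It sets out from diol 23: MeLi (2 equiv), then t-BuLi (2 equiv) in Et2O at −78 °C (iodine–lithium exchange on the dialkoxide), then CO2 should give, after mildly acidic work-up, the (Z)-hydroxy acid F7. F7 should lactonise on standing or on brief exposure to PPTS, and the route is rejoined at 24.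

**Further compounds**

F1 | step 18 | (R)-5-[(1E,5E)-6-(acetoxymethyl)-8-(tert-butyldimethylsilyloxy)-2-[(4-methoxybenzyloxy)methyl]octa-1,5-dien-1-yl]-3-[(4,4,5,5-tetramethyl-1,3,2-dioxaborolan-2-yl)methyl]furan-2(5H)-one | CC(=O)OC/C(CCO[Si](C)(C)C(C)(C)C)=C/CC/C(COCc1ccc(OC)cc1)=C\[C@H]1OC(=O)C(CB2OC(C)(C)C(C)(C)O2)=C1
F2 | step 18 | (R)-5-[(1E,5E)-6-(acetoxymethyl)-8-hydroxy-2-[(4-methoxybenzyloxy)methyl]octa-1,5-dien-1-yl]-3-[(4,4,5,5-tetramethyl-1,3,2-dioxaborolan-2-yl)methyl]furan-2(5H)-one | CC(=O)OC/C(CCO)=C/CC/C(COCc1ccc(OC)cc1)=C\[C@H]1OC(=O)C(CB2OC(C)(C)C(C)(C)O2)=C1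
F3 | step 18 | (R)-5-[(1E,5E)-6-(acetoxymethyl)-2-[(4-methoxybenzyloxy)methyl]-8-oxoocta-1,5-dien-1-yl]-3-[(4,4,5,5-tetramethyl-1,3,2-dioxaborolan-2-yl)methyl]furan-2(5H)-one | CC(=O)OC/C(CC=O)=C/CC/C(COCc1ccc(OC)cc1)=C\[C@H]1OC(=O)C(CB2OC(C)(C)C(C)(C)O2)=C1
F4 | step 18 | O-(4,4,5,5-tetramethyl-1,3,2-dioxaborolan-2-yl) derivative of 31 (cyclic pinacol borate at the C8 oxygen) | CC4(C)OB(OC4(C)C)O[C@H]1C/C(COC(C)=O)=C\CC/C(COCc3ccc(OC)cc3)=C\[C@H]2OC(=O)C(=C)[C@H]12
F5 | step 10 | racemic (5E,9E)-10-(acetoxymethyl)-12-(tert-butyldimethylsilyloxy)-6-[(4-methoxybenzyloxy)methyl]-1-(triethylsilyloxy)dodeca-5,9-dien-2-yn-4-ol | CC(=O)OC/C(CCO[Si](C)(C)C(C)(C)C)=C/CC/C(COCc1ccc(OC)cc1)=C\C(O)C#CCO[Si](CC)(CC)CC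
F6 | step 10 | (5E,9E)-10-(acetoxymethyl)-12-(tert-butyldimethylsilyloxy)-6-[(4-methoxybenzyloxy)methyl]-1-(triethylsilyloxy)dodeca-5,9-dien-2-yn-4-one | CC(=O)OC/C(CCO[Si](C)(C)C(C)(C)C)=C/CC/C(COCc1ccc(OC)cc1)=C\C(=O)C#CCO[Si](CC)(CC)CC
F7 | step 12 | (2Z,4R,5E,9E)-4-hydroxy-10-(hydroxymethyl)-6-[(4-methoxybenzyloxy)methyl]-12-(tert-butyldimethylsilyloxy)-2-[(triethylsilyloxy)methyl]dodeca-2,5,9-trienoic acid | OC/C(CCO[Si](C)(C)C(C)(C)C)=C/CC/C(COCc1ccc(OC)cc1)=C\[C@@H](O)/C=C(\C(O)=O)CO[Si](CC)(CC)CC
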